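Take the amounts first: this flask holds 500 G for each L. But G also goes to E and X also dies, so reckon a chain's length from times, not from the charge.

G 0.20 M; L 0.40 mM; J 0.23 mM; time 8.0 h

    G → E (k1 = 2.6 × 10⁻⁴ s⁻¹)
    D + X → G + X, rate k2*[X] as long as [D] is above zero (k2 = 0.046 s⁻¹)
    G + X → D + X, rate k3*[X]*[G] (k3 = 0.51 L mol⁻¹ s⁻¹)
    L + J → L.J (k4 = 110 L mol⁻¹ s⁻¹)
    X → Q (k5 = 3.6 × 10⁻⁴ s⁻¹)
    G + L → X + D (k6 = 0.044 L mol⁻¹ s⁻¹)

1. average number of monomer units in a chain (chains begun, living or dead) at 8.0 h
2. part of the G that has reacted at 8.0 h

Turn the constants into times. G lives 64.1 min against its loss to E, and X lives 46.3 min. At full charge a chain adds a unit every 9.80 s and sheds one every 21.7 s. With G as a fraction of its charge, growth balances shedding at 45.1%, the equilibrium monomer level.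

For c, reckon the fraction of G left after 8.0 h:

left = exp(−8.0 h/64.1 min) = 0.0560%

So c stands near 99.9%.

For dp, follow one chain. Its growth fades with G and its survival together, over a joint lifetime of 26.9 min, while shedding fades with survival:

units = 1 + 26.9 min/9.80 s − 46.3 min/21.7 s = 1 + 165 − 128 = 37.7

Call this the lone-chain yield: the units a chain ends with if its neighbours leave G untouched.

Doubt the start: chains might begin late. But L lives 114 s against G, much shorter than G's lifetime, so take birth at full charge.

Doubt the word "lone". As a first estimate, count the chains as L less J, 0.170 mM. While they live, their growth alone draws on G at 8.67 × 10⁻⁵ s⁻¹, a third of the loss to E at the same G. Charge that draw for the whole run and the yield falls to 17.6, which is too harsh, since X lives 46.3 min, shorter than the run. Commit to dp between 17.6 and 37.7.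

The forecast gave dp 27, within 19 to 36, and c 99.9%, with G going "nearly all of it to E rather than into chains".

The flask gives dp 29.5 and c 99.9%. The average stood at 48.9 after 0.800 h and then fell. Read the shortfall from the lone-chain yield as 8.24 units, with Q ending at 1.90 × 10⁻⁴ M.

Now take the neighbour flask with 3.9 × 10⁻⁴ M of J, where Q ends at 1.09 × 10⁻⁴ M. The lone-chain yield holds no J, so it stays 37.7. Scale the shortfall with Q and reckon dp 33.0. The neighbour flask gives 33.5.

The numbers are invented; the run is a simulation.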